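(The runs come from a simulation with made-up constants; scatter was added.)

Molar minutes are the unit to reckon in, and the gauge to watch is exposure: the area under cZ against time, in M·min.

| flask | Q | Z | time |
|---|---|---|---|
| west | 0.300 M | 0.300 M |  |
| east | 0.900 M | 0.300 M |  |
| south-east | 0.300 M | 0.150 M |  |
| south-west | 0.150 M | 0.900 M | 35 min |

- west run (time / min: [J] / M): 2.0: 0.0140; 6.0: 0.0363; 12: 0.0614; 18: 0.0794; 26: 0.0965; 35: 0.1093
- east run (time / min: [J] / M): 2.0: 0.0408; 6.0: 0.0976; 12: 0.1502; 18: 0.1805; 26: 0.2029; 35: 0.2190
- south-east run (time / min: [J] / M): 2.0: 0.0075; 6.0: 0.0190; 12: 0.0366; 18: 0.0482; 26: 0.0581; 35: 0.0665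

(scatter of a reading: 9 × 10⁻⁴ M)

* reaction order in [Z] at the outset, round the charge of the west run, defined at two percent of the Q turned into J
* reaction order in [Q] at the outset, round the charge of the west run, defined at two percent of the Q turned into J (one fixed amount of J, the same in the runs compared)
* J in the south-west run at 35 min, as a share of the Q charged
* which of these the readings show (the product reacts on with the second partner / two substrates go astray together / the second partner is lost in pairs)

- Overall: Q + Z -> J.
- Constant volume, constant temperature.
- "The second partner" is Z.
- An order is taken over about fifteen percent of the charge, up and down.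

At the first reading, J in the east run over J in the west run gives an order of 0.974 in Q, and the south-east run gives 0.900 in Z. I read both as about first order, within the scatter. The balance of Q then says that the logarithm of Q charged over Q left equals k times the exposure. The first west reading gives k = 0.0815 /M/min, so 212 M·s is the quarter exposure: the area under cZ that turns a quarter of the Q in these flasks, whatever its charge.

Now the balance of Z. Late in the west run the slope of J gives cZ near 0.0885 M, and J stands near 0.103 M, so 0.109 M of Z is missing. I take it as lost in pairs, at a rate a times the square of cZ. A hyperbolic fall of cZ then gives a = 0.134 /M/min.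

The ladder of the south-west flask, where Q is the limiting reagent, runs as follows. Pairs halve cZ in 8.28 min. Z turns Q over more slowly, in 13.6 min, which is still shorter than the 35 min of the reading. Q turns Z over in 81.8 min, longer than that reading time. So in my reckoning pairs thin Z and I drop what Q takes of it: the exposure comes to 740 M·s, and my share is 63.4%.

The forecast gives 1.02 in Z, 1.05 in Q and 64% (range 56% to 72%), and it names the second partner is lost in pairs, since that loss “fits east and west, and south-east less well”.

The flask gives 1.0 in Z, 1.0 in Q, 65.6%, and the second partner is lost in pairs.

    Q + Z → J (0.08760 /M/min)
    Q + Z → X (0.004590 /M/min)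
    2 Z → Ky (0.05412 /M/min)

In the south-west flask both steps ran from the start: pairs took Z with a first half-life of 10.3 min, while Q went to J, and to X at 5.24% of the rate of J, so with both routes of Q counted the J at 35 min stands for 762 M·s of exposure, a mean cZ of 0.363 M against a charge of 0.900 M. Counted the same way, my quarter exposure of 212 M·s becomes 199 M·s, and in the east flask J reached a quarter of the Q charged at 42.5 min, which gives a mean cZ of 0.0780 M against a charge of 0.300 M.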